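The trimer is cut at both methylene bridges into ring B, used as the bis(aminomethyl) derivative of phlorisovalerophenone, and two copies of one monomer (rings A and C). The route depends on how that monomer is made. Its three contiguous ring carbons C6(OH), C1(isovaleryl) and C2(OMe) are what a 3-methoxyaryne gives after taking up isovaleric acid. One operation forms the C6–O and C1–acyl bonds, and the C2 methoxy group fixes the orientation. Methylating the free triol would instead hit the unchelated C4 hydroxyl. The precursor is an ortho-silylaryl triflate (OTf on C6, SiMe3 on C1) that already carries C2–OMe, C3–Me and a benzyl-protected C4 oxygen.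

Key step: step 8

Remark: rings A and C are numbered C1 (isovaleryl), C2 (OMe), C3 (Me), C4 (OH), C5 (bridge carbon), C6 (OH). The target has no stereocentre, so no SMILES carries a stereo descriptor.

Step 1
Reactants: 1 3-methoxy-2-methylphenol
Product: 2 triisopropyl(3-methoxy-2-methylphenoxy)silane
Conditions: TIPSCl (1.2 equiv), imidazole (2.5 equiv), DMF, rt
Reagents that add atoms: chlorotriisopropylsilane, CC(C)[Si](Cl)(C(C)C)C(C)C
Why: Routine O-silylation of a phenol, chosen because the bulky, non-coordinating TIPS ether on the C4 oxygen will later shield the neighbouring C5–H from metalation.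

Step 2
Reactants: 2 triisopropyl(3-methoxy-2-methylphenoxy)silane
Product: 4 3-methoxy-4-methyl-5-[(triisopropylsilyl)oxy]phenol, via arylboronate 3 (not isolated)
Conditions: [Ir(OMe)(cod)]2 (1.5 mol %), 4,4'-di-tert-butyl-2,2'-bipyridine (3 mol %), B2pin2 (1.0 equiv), THF, 80 °C; then 30% H2O2, 1 M aq NaOH, 0 °C
Reagents that add atoms: bis(pinacolato)diboron, CC1(C)OB(OC1(C)C)B1OC(C)(C)C(C)(C)O1 (boryl group of 3); hydrogen peroxide, OO (new oxygen of 4)
Why: Sterically governed iridium-catalysed C–H borylation should pick the only ring CH without an ortho neighbour (future C6, meta to both oxygens), and one-pot peroxide oxidation of the C–B bond is the standard arene-to-phenol sequence, run cold and briefly so that the hindered TIPS ether survives.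

Step 3
Reactants: 4 3-methoxy-4-methyl-5-[(triisopropylsilyl)oxy]phenol
Product: 5 3-methoxy-4-methyl-5-[(triisopropylsilyl)oxy]phenyl N-isopropylcarbamate
Conditions: i-PrNCO (1.5 equiv), Et3N (0.2 equiv), CH2Cl2, rt
Reagents that add atoms: isopropyl isocyanate, CC(C)N=C=O
Why: Base-catalysed addition of a phenol to an isocyanate gives an O-aryl carbamate that is a strong metalation director and, because it keeps an N–H, can later be removed by mild base instead of hydride or hot alkali.

Step 4
Reactants: 5 3-methoxy-4-methyl-5-[(triisopropylsilyl)oxy]phenyl N-isopropylcarbamate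
Product: 9 3-methoxy-4-methyl-5-[(triisopropylsilyl)oxy]-2-(trimethylsilyl)phenyl N-isopropylcarbamate, via N-silyl carbamate 6 (not isolated), via aryllithium 7 (not isolated), via N,C-disilyl carbamate 8 (not isolated)
Conditions: TBSOTf (1.1 equiv), TMEDA (1.1 equiv), Et2O, 0 °C to rt; TMEDA (2 equiv), n-BuLi (2 equiv), −78 °C; TMSCl (3 equiv), −78 °C to rt; cold 1 M aq NaHSO4, brief contact
Reagents that add atoms: chlorotrimethylsilane, C[Si](C)(C)Cl; for the intermediates only: tert-butyldimethylsilyl triflate, CC(C)(C)[Si](C)(C)OS(=O)(=O)C(F)(F)F, and n-butyllithium, [Li]CCCC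
Why: Directed ortho-metalation after transient N-silylation of the carbamate should remove the proton at C1, where the carbamate and the C2 methoxy group cooperate, while the other ortho site (C5) lies under the TIPS ether, the low temperature suppresses the anionic Fries shift, and the N–Si bond falls off on work-up.

Step 5
Reactants: 9 3-methoxy-4-methyl-5-[(triisopropylsilyl)oxy]-2-(trimethylsilyl)phenyl N-isopropylcarbamate
Product: 10 5-hydroxy-3-methoxy-4-methyl-2-(trimethylsilyl)phenyl N-isopropylcarbamate
Conditions: TBAF (1.05 equiv), AcOH (1.05 equiv), THF, 0 °C, short reaction time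
Reagents that add atoms: none
Why: Fluoride-induced O-desilylation cleaves the phenolic Si–O bond much faster than the crowded aryl C–SiMe3 bond, and the acetic acid buffer keeps the medium too weakly basic for E1cB loss of the carbamate or carbanion-type protodesilylation.

Step 6
Reactants: 10 5-hydroxy-3-methoxy-4-methyl-2-(trimethylsilyl)phenyl N-isopropylcarbamate
Product: 11 5-(benzyloxy)-3-methoxy-4-methyl-2-(trimethylsilyl)phenyl N-isopropylcarbamate
Conditions: BnOH (1.2 equiv), PPh3 (1.3 equiv), DIAD (1.3 equiv), THF, 0 °C to rt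
Reagents that add atoms: benzyl alcohol, OCc1ccccc1
Why: The Mitsunobu etherification is essentially neutral and alkylates only the phenol (the carbamate N–H is far less acidic), so the base-labile carbamate and the acid-labile electron-rich aryl silane are both spared and a fluoride-proof protecting group is installed on the C4 oxygen.

Step 7
Reactants: 11 5-(benzyloxy)-3-methoxy-4-methyl-2-(trimethylsilyl)phenyl N-isopropylcarbamate
Product: 13 5-(benzyloxy)-3-methoxy-4-methyl-2-(trimethylsilyl)phenyl trifluoromethanesulfonate, via silylphenol 12 (not isolated)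
Conditions: DBU (1.5 equiv), Et2NH (1.2 equiv), MeCN, 40 °C; then PhNTf2 (1.5 equiv), rt
Reagents that add atoms: N-phenylbis(trifluoromethanesulfonimide), O=S(=O)(N(c1ccccc1)S(=O)(=O)C(F)(F)F)C(F)(F)F
Why: DBU fragments the N–H carbamate by E1cB into phenoxide and isopropyl isocyanate, diethylamine traps the isocyanate as a urea, and the phenoxide of 12 is sulfonylated in the same flask by the mild triflyl donor, which is the established one-pot carbamate-to-triflate conversion for ortho-silylaryl triflates.

Step 8
Reactants: 13 5-(benzyloxy)-3-methoxy-4-methyl-2-(trimethylsilyl)phenyl trifluoromethanesulfonate; 14 isovaleric acid (3-methylbutanoic acid)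
Product: 18 1-[4-(benzyloxy)-6-hydroxy-2-methoxy-3-methylphenyl]-3-methylbutan-1-one, via aryne 15 (not isolated), via aryl anion 16 (not isolated), via benzoxetene alkoxide 17 (not isolated)
Conditions: 14 (1.1 equiv), CsF (4 equiv), THF (about 0.02 M), 125 °C, sealed tube; aq NH4Cl
Reagents that add atoms: cesium fluoride, [Cs+].[F-] (counter-ion of intermediates 16 and 17 only; the acyl and oxygen atoms come from reactant 14)
Why: Fluoride attacks the SiMe3 group of 13 and triflate departs, giving aryne 15, whose C1≡C6 bond is distorted by the σ-withdrawing C2 methoxy group so that C6 becomes the more electrophilic end. The carboxylate of 14 therefore bonds through oxygen to C6 and leaves the charge on C1 (16), next to the stabilising C2–O dipole. This carbanion adds to the ester carbonyl (4-exo-trig) to give the strained alkoxide 17, which reopens by C–O cleavage to the chelated ortho-acyl phenoxide, so no ring and no stereocentre remain in 18. The reaction type is the known fluoride-induced insertion of arynes into the C–O bond of carboxylic acids, an intermolecular relative of the anionic ortho-Fries shift. Regioselectivity is the one selectivity required, and the methoxy group secures it because the other flank of the triple bond (C5) bears only hydrogen and the remote C4 benzyloxy group exerts a much weaker bias. High dilution and high temperature favour the intramolecular acyl shift over protonation of 16, and the benzyl ether keeps the C4 oxygen from acting as a competing nucleophile.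

Step 9
Reactants: 18 1-[4-(benzyloxy)-6-hydroxy-2-methoxy-3-methylphenyl]-3-methylbutan-1-one
Product: 19 1-(4,6-dihydroxy-2-methoxy-3-methylphenyl)-3-methylbutan-1-one (ring A/C monomer)
Conditions: H2 (1 atm), 10% Pd/C, EtOAc, rt
Reagents that add atoms: none
Why: Catalytic hydrogenolysis of the benzyl aryl ether is fast at one atmosphere, whereas the hydrogen-bonded, electron-rich aryl ketone is slow to reduce under these conditions.

Step 10
Reactants: 20 phloroglucinol (anhydrous); 21 isovaleryl chloride
Product: 22 1-(2,4,6-trihydroxyphenyl)-3-methylbutan-1-one (phlorisovalerophenone)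
Conditions: AlCl3 (3.5 equiv), CH2Cl2/PhNO2, 0 to 45 °C; ice/aq HCl
Reagents that add atoms: isovaleryl chloride 21, CC(C)CC(Cl)=O
Why: Friedel–Crafts C-acylation of phloroglucinol is the classical entry to acylphloroglucinols, and the first acyl group deactivates the ring and chelates aluminium so that monoacylation should prevail.

Step 11
Reactants: 22 1-(2,4,6-trihydroxyphenyl)-3-methylbutan-1-one
Product: 24 1-{3,5-bis[(dimethylamino)methyl]-2,4,6-trihydroxyphenyl}-3-methylbutan-1-one, via mono-Mannich base 23 (not isolated)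
Conditions: 37% aq HCHO (2.2 equiv) premixed with 40% aq Me2NH (2.4 equiv), EtOH, 0 °C to rt
Reagents that add atoms: formaldehyde, C=O; dimethylamine, CNC
Why: In this double Mannich aminomethylation the two remaining ring CH of the acylphloroglucinol are strongly nucleophilic, a slight excess of the preformed hemiaminal at low temperature should convert both before any amine is lost, and the inner salt is expected to crystallise from ethanol.

Step 12
Reactants: 24 1-{3,5-bis[(dimethylamino)methyl]-2,4,6-trihydroxyphenyl}-3-methylbutan-1-one; 19 1-(4,6-dihydroxy-2-methoxy-3-methylphenyl)-3-methylbutan-1-one (2.1 equiv)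
Product: 28 1-(3,5-bis{[2,6-dihydroxy-4-methoxy-3-methyl-5-(3-methylbutanoyl)phenyl]methyl}-2,4,6-trihydroxyphenyl)-3-methylbutan-1-one (CNP0158539.0), via quinone methide 25 (not isolated), via mono-coupled Mannich base 26 (not isolated), via second quinone methide 27 (not isolated)
Conditions: 1,4-dioxane, 100 °C, slow argon purge; dilute aq HCl wash
Reagents that add atoms: none
Why: Thermal loss of volatile dimethylamine from the zwitterionic phenolic Mannich base unmasks ortho-quinone methide 25, which is captured at the only free ring carbon (C5) of 19 in a conjugate Friedel–Crafts-type addition, and repetition on the second arm (26, then 27) completes the ring A–CH2–ring B–CH2–ring C array, self-condensation being blocked because 24 has no free ring CH and 19 has no leaving group.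

Compound list
1 | 3-methoxy-2-methylphenol | COc1cccc(O)c1C | starting material
2 | triisopropyl(3-methoxy-2-methylphenoxy)silane | COc1cccc(O[Si](C(C)C)(C(C)C)C(C)C)c1C | intermediate
3 | 2-{3-methoxy-4-methyl-5-[(triisopropylsilyl)oxy]phenyl}-4,4,5,5-tetramethyl-1,3,2-dioxaborolane | COc1cc(B2OC(C)(C)C(C)(C)O2)cc(O[Si](C(C)C)(C(C)C)C(C)C)c1C | intermediate
4 | 3-methoxy-4-methyl-5-[(triisopropylsilyl)oxy]phenol | COc1cc(O)cc(O[Si](C(C)C)(C(C)C)C(C)C)c1C | intermediate
5 | 3-methoxy-4-methyl-5-[(triisopropylsilyl)oxy]phenyl N-isopropylcarbamate | COc1cc(OC(=O)NC(C)C)cc(O[Si](C(C)C)(C(C)C)C(C)C)c1C | intermediate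
6 | 3-methoxy-4-methyl-5-[(triisopropylsilyl)oxy]phenyl N-(tert-butyldimethylsilyl)-N-isopropylcarbamate | COc1cc(OC(=O)N(C(C)C)[Si](C)(C)C(C)(C)C)cc(O[Si](C(C)C)(C(C)C)C(C)C)c1C | intermediate
7 | 2-lithio derivative of 6 (lithium on the carbon between OMe and the carbamate oxygen) | COc1c(C)c(O[Si](C(C)C)(C(C)C)C(C)C)cc(OC(=O)N(C(C)C)[Si](C)(C)C(C)(C)C)c1[Li] | intermediate
8 | 3-methoxy-4-methyl-5-[(triisopropylsilyl)oxy]-2-(trimethylsilyl)phenyl N-(tert-butyldimethylsilyl)-N-isopropylcarbamate | COc1c(C)c(O[Si](C(C)C)(C(C)C)C(C)C)cc(OC(=O)N(C(C)C)[Si](C)(C)C(C)(C)C)c1[Si](C)(C)C | intermediate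
9 | 3-methoxy-4-methyl-5-[(triisopropylsilyl)oxy]-2-(trimethylsilyl)phenyl N-isopropylcarbamate | COc1c(C)c(O[Si](C(C)C)(C(C)C)C(C)C)cc(OC(=O)NC(C)C)c1[Si](C)(C)C | intermediate
10 | 5-hydroxy-3-methoxy-4-methyl-2-(trimethylsilyl)phenyl N-isopropylcarbamate | COc1c(C)c(O)cc(OC(=O)NC(C)C)c1[Si](C)(C)C | intermediate
11 | 5-(benzyloxy)-3-methoxy-4-methyl-2-(trimethylsilyl)phenyl N-isopropylcarbamate | COc1c(C)c(OCc2ccccc2)cc(OC(=O)NC(C)C)c1[Si](C)(C)C | intermediate
12 | 5-(benzyloxy)-3-methoxy-4-methyl-2-(trimethylsilyl)phenol | COc1c(C)c(OCc2ccccc2)cc(O)c1[Si](C)(C)C | intermediate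
13 | 5-(benzyloxy)-3-methoxy-4-methyl-2-(trimethylsilyl)phenyl trifluoromethanesulfonate | COc1c(C)c(OCc2ccccc2)cc(OS(=O)(=O)C(F)(F)F)c1[Si](C)(C)C | intermediate
14 | isovaleric acid (3-methylbutanoic acid) | CC(C)CC(=O)O | starting material
15 | 5-(benzyloxy)-3-methoxy-4-methylbenzyne (triple bond C1–C2, OMe on C3 in benzyne numbering) | COC1=C(C)C(OCc2ccccc2)=CC#C1 | intermediate
16 | cesium 4-(benzyloxy)-2-methoxy-3-methyl-6-[(3-methylbutanoyl)oxy]benzen-1-ide | COc1c(C)c(OCc2ccccc2)cc(OC(=O)CC(C)C)[c-]1.[Cs+] | intermediate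
17 | cesium 5-(benzyloxy)-3-methoxy-4-methyl-2-(2-methylpropyl)-2H-benzo[b]oxet-2-olate | COc1c(C)c(OCc2ccccc2)cc2OC([O-])(CC(C)C)c12.[Cs+] | intermediate
18 | 1-[4-(benzyloxy)-6-hydroxy-2-methoxy-3-methylphenyl]-3-methylbutan-1-one | COc1c(C)c(OCc2ccccc2)cc(O)c1C(=O)CC(C)C | intermediate
19 | 1-(4,6-dihydroxy-2-methoxy-3-methylphenyl)-3-methylbutan-1-one | COc1c(C)c(O)cc(O)c1C(=O)CC(C)C | intermediate
20 | phloroglucinol | Oc1cc(O)cc(O)c1 | starting material
21 | isovaleryl chloride | CC(C)CC(Cl)=O | starting material
22 | 1-(2,4,6-trihydroxyphenyl)-3-methylbutan-1-one | CC(C)CC(=O)c1c(O)cc(O)cc1O | intermediate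
23 | 1-{3-[(dimethylamino)methyl]-2,4,6-trihydroxyphenyl}-3-methylbutan-1-one | CC(C)CC(=O)c1c(O)cc(O)c(CN(C)C)c1O | intermediate
24 | 1-{3,5-bis[(dimethylamino)methyl]-2,4,6-trihydroxyphenyl}-3-methylbutan-1-one | CC(C)CC(=O)c1c(O)c(CN(C)C)c(O)c(CN(C)C)c1O | intermediate
25 | 2-[(dimethylamino)methyl]-3,5-dihydroxy-4-(3-methylbutanoyl)-6-methylidenecyclohexa-2,4-dien-1-one | C=C1C(=O)C(CN(C)C)=C(O)C(C(=O)CC(C)C)=C1O | intermediate
26 | 1-(3-{[2,6-dihydroxy-4-methoxy-3-methyl-5-(3-methylbutanoyl)phenyl]methyl}-5-[(dimethylamino)methyl]-2,4,6-trihydroxyphenyl)-3-methylbutan-1-one | COc1c(C)c(O)c(Cc2c(O)c(CN(C)C)c(O)c(C(=O)CC(C)C)c2O)c(O)c1C(=O)CC(C)C | intermediate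
27 | 2-{[2,6-dihydroxy-4-methoxy-3-methyl-5-(3-methylbutanoyl)phenyl]methyl}-3,5-dihydroxy-4-(3-methylbutanoyl)-6-methylidenecyclohexa-2,4-dien-1-one | C=C1C(=O)C(Cc2c(O)c(C)c(OC)c(C(=O)CC(C)C)c2O)=C(O)C(C(=O)CC(C)C)=C1O | intermediate
28 | 1-(3,5-bis{[2,6-dihydroxy-4-methoxy-3-methyl-5-(3-methylbutanoyl)phenyl]methyl}-2,4,6-trihydroxyphenyl)-3-methylbutan-1-one (CNP0158539.0) | COc1c(C)c(O)c(Cc2c(O)c(Cc3c(O)c(C)c(OC)c(C(=O)CC(C)C)c3O)c(O)c(C(=O)CC(C)C)c2O)c(O)c1C(=O)CC(C)C | target

Total step count: 12. Longest linear sequence: 10 (steps 1–9, then step 12). Steps 10 and 11 form the short convergent branch.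

Steps most likely to fail

Step 8. The aryl anion may be protonated by bifluoride or unreacted acid before it reaches the ester carbonyl, which would stop the sequence at plain O-arylation. The product phenoxide may also add to a second aryne. The fallback avoids the aryne, sets out from 5 and comes back at 19. Carbamate 5 is N-silylated and lithiated as in step 4 (6, then 7). Aryllithium 7 is quenched at −78 °C with N-methoxy-N,3-dimethylbutanamide (Weinreb ketone synthesis) to give the N-silylated keto carbamate F1, which loses its N–Si bond on aqueous work-up to give the keto carbamate F2. DBU/Et2NH in MeCN then releases the chelated phenol as the TIPS-protected hydroxy ketone F3. TBAF/AcOH in THF removes the silyl ether and should deliver monomer 19, so the acyl group still ends up beside methoxy but by directed metalation.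

Step 12. The methylene bridges may open and re-form under the hot, amine-containing conditions, scrambling the rings. The second arm may couple incompletely, and amine may re-add to the quinone methides. The fallback reverses the polarity, sets out from 19 and 22 and comes back at 28. Monomer 19 is aminomethylated at its single free carbon C5 (HCHO/Me2NH, EtOH, 0 °C) to give the monomer Mannich base F4. Two equivalents of this are added slowly to phlorisovalerophenone 22 in warm dioxane. Each molecule releases the monomer quinone methide F5, which is taken up by a free ring CH of ring B, first giving the mono-bridged dimer F6 and then 28. The electrophile then never carries a second leaving group and can be kept at low concentration.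

Step 5. Fluoride may attack the aryl C–Si bond, a protodesilylation helped by the two flanking oxygen substituents, or the basic medium may strip the N–H carbamate. The fallback puts silicon on carbon only after the protecting-group exchange, sets out from 5 (through 6 and 7, made as in step 4) and comes back at 11. Aryllithium 7 is quenched with I2 to give the N-silylated aryl iodide F7, and work-up gives the aryl iodide F8, whose C–I bond is indifferent to fluoride. TBAF/AcOH gives the iodophenol F9 and Mitsunobu benzylation gives the benzyl ether F10. TBSOTf/TMEDA converts this into the N-silyl carbamate F11. Iodine–lithium exchange with n-BuLi at −78 °C gives the aryllithium F12, and TMSCl gives the N,C-disilyl carbamate F13. The bisulfate work-up then leaves 11.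

Further compounds
F1 | step 8 | 3-methoxy-4-methyl-2-(3-methylbutanoyl)-5-[(triisopropylsilyl)oxy]phenyl N-(tert-butyldimethylsilyl)-N-isopropylcarbamate | COc1c(C)c(O[Si](C(C)C)(C(C)C)C(C)C)cc(OC(=O)N(C(C)C)[Si](C)(C)C(C)(C)C)c1C(=O)CC(C)C
F2 | step 8 | 3-methoxy-4-methyl-2-(3-methylbutanoyl)-5-[(triisopropylsilyl)oxy]phenyl N-isopropylcarbamate | COc1c(C)c(O[Si](C(C)C)(C(C)C)C(C)C)cc(OC(=O)NC(C)C)c1C(=O)CC(C)C
F3 | step 8 | 1-{6-hydroxy-2-methoxy-3-methyl-4-[(triisopropylsilyl)oxy]phenyl}-3-methylbutan-1-one | COc1c(C)c(O[Si](C(C)C)(C(C)C)C(C)C)cc(O)c1C(=O)CC(C)C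
F4 | step 12 | 1-{3-[(dimethylamino)methyl]-2,4-dihydroxy-6-methoxy-5-methylphenyl}-3-methylbutan-1-one | COc1c(C)c(O)c(CN(C)C)c(O)c1C(=O)CC(C)C
F5 | step 12 | 5-hydroxy-3-methoxy-2-methyl-4-(3-methylbutanoyl)-6-methylidenecyclohexa-2,4-dien-1-one | C=C1C(=O)C(C)=C(OC)C(C(=O)CC(C)C)=C1O
F6 | step 12 | 1-(3-{[2,6-dihydroxy-4-methoxy-3-methyl-5-(3-methylbutanoyl)phenyl]methyl}-2,4,6-trihydroxyphenyl)-3-methylbutan-1-one | COc1c(C)c(O)c(Cc2c(O)cc(O)c(C(=O)CC(C)C)c2O)c(O)c1C(=O)CC(C)C
F7 | step 5 | 2-iodo-3-methoxy-4-methyl-5-[(triisopropylsilyl)oxy]phenyl N-(tert-butyldimethylsilyl)-N-isopropylcarbamate | COc1c(C)c(O[Si](C(C)C)(C(C)C)C(C)C)cc(OC(=O)N(C(C)C)[Si](C)(C)C(C)(C)C)c1I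
F8 | step 5 | 2-iodo-3-methoxy-4-methyl-5-[(triisopropylsilyl)oxy]phenyl N-isopropylcarbamate | COc1c(C)c(O[Si](C(C)C)(C(C)C)C(C)C)cc(OC(=O)NC(C)C)c1I
F9 | step 5 | 5-hydroxy-2-iodo-3-methoxy-4-methylphenyl N-isopropylcarbamate | COc1c(C)c(O)cc(OC(=O)NC(C)C)c1I
F10 | step 5 | 5-(benzyloxy)-2-iodo-3-methoxy-4-methylphenyl N-isopropylcarbamate | COc1c(C)c(OCc2ccccc2)cc(OC(=O)NC(C)C)c1I
F11 | step 5 | 5-(benzyloxy)-2-iodo-3-methoxy-4-methylphenyl N-(tert-butyldimethylsilyl)-N-isopropylcarbamate | COc1c(C)c(OCc2ccccc2)cc(OC(=O)N(C(C)C)[Si](C)(C)C(C)(C)C)c1I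
F12 | step 5 | 5-(benzyloxy)-2-lithio-3-methoxy-4-methylphenyl N-(tert-butyldimethylsilyl)-N-isopropylcarbamate | COc1c(C)c(OCc2ccccc2)cc(OC(=O)N(C(C)C)[Si](C)(C)C(C)(C)C)c1[Li]
F13 | step 5 | 5-(benzyloxy)-3-methoxy-4-methyl-2-(trimethylsilyl)phenyl N-(tert-butyldimethylsilyl)-N-isopropylcarbamate | COc1c(C)c(OCc2ccccc2)cc(OC(=O)N(C(C)C)[Si](C)(C)C(C)(C)C)c1[Si](C)(C)C
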